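Everything rests on cutting ring C at the C4–C4a bond. C4a sits ortho to O1 and para to the C7 oxygen of ring A, so an iodine installed there marks the only carbon that can become nucleophilic. C2, C3, C4 and the oxygens on C3 and C4 arrive together in an aryl glycidic Weinreb amide, which the ring A phenol opens at its benzylic carbon. Iodine–magnesium exchange and intramolecular acylation then forge C4–C4a and close ring C as a 3-silyloxyflavanone in one acid-free operation that spares the prenyl ether. The precursor is the anti α-silyloxy-β-(2-iodo-5-prenyloxyphenoxy) Weinreb amide carrying the 3,4-dimethoxyphenyl group. Desilylation and oxidation then erase both stereocentres.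

Key step: step 5

Assumption: all chiral intermediates are racemic with one enantiomer drawn, and minor diastereomers from steps 2 and 3 need not be removed because C2 and C3 both become sp2 in the last step.

Step 1
Reactants: 1 4-iodoresorcinol (4-iodobenzene-1,3-diol); 2 prenyl bromide (1-bromo-3-methylbut-2-ene)
Product: 3 2-iodo-5-(3-methylbut-2-enyloxy)phenol
Conditions: K2CO3 (1.1 equiv), 2 (1.0 equiv), acetone, rt to 40 °C
Reagents that add atoms: none
Why: Williamson ether synthesis in which the hydroxyl para to iodine, free of the ortho-iodine steric screen and giving the more nucleophilic phenoxide, should take up the single equivalent of allylic bromide by SN2 at the primary carbon, and because the iodine is already in place the trisubstituted alkene never meets an electrophilic iodinating agent.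

Step 2
Reactants: 4 veratraldehyde (3,4-dimethoxybenzaldehyde); 5 2-chloro-N-methoxy-N-methylacetamide
Product: 7 rac-trans-3-(3,4-dimethoxyphenyl)-N-methoxy-N-methyloxirane-2-carboxamide [(2R,3S) drawn], via potassium chlorohydrin alkoxide 6 (not isolated)
Conditions: KOtBu (1.1 equiv, added last), THF, −40 to 0 °C
Reagents that add atoms: none
Why: Darzens condensation of an α-chloro amide: the potassium enolate adds reversibly to the aldehyde and the chlorohydrin alkoxide 6 that can close with aryl and carboxamide groups apart displaces chloride fastest, which sets both stereocentres as the racemic trans epoxide and delivers the Weinreb amide at the outset, so no ester-to-amide exchange with organomagnesium or aluminium reagents is ever needed beside the aryl iodide.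

Step 3
Reactants: 7 rac-trans-glycidic Weinreb amide; 3 2-iodo-5-(3-methylbut-2-enyloxy)phenol
Product: 8 rac-anti-3-(3,4-dimethoxyphenyl)-2-hydroxy-3-[2-iodo-5-(3-methylbut-2-enyloxy)phenoxy]-N-methoxy-N-methylpropanamide [(2R,3R) drawn]
Conditions: 3 (1.1 equiv), Cs2CO3 (0.3 equiv), DMF, 60 °C
Reagents that add atoms: none
Why: Base-catalysed SN2 opening of an aryl glycidic amide by a phenoxide: the 3,4-dimethoxyphenyl group weakens the benzylic C–O bond and directs attack to that carbon (future C2), inversion there converts the trans epoxide into the anti hydroxy ether while the carbinol centre (future C3) is untouched, and excess phenol reprotonates the alkoxide so that aryl iodide, prenyl ether and amide see only mild carbonate base.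

Step 4
Reactants: 8 rac-anti-hydroxy amide
Product: 9 rac-anti-2-(tert-butyldimethylsilyloxy)-3-(3,4-dimethoxyphenyl)-3-[2-iodo-5-(3-methylbut-2-enyloxy)phenoxy]-N-methoxy-N-methylpropanamide [(2R,3R) drawn]
Conditions: TBSOTf (1.3 equiv), 2,6-lutidine (2 equiv), CH2Cl2, 0 °C
Reagents that add atoms: tert-butyldimethylsilyl triflate (TBSOTf), CC(C)(C)[Si](C)(C)OS(=O)(=O)C(F)(F)F
Why: Silylation of a hindered secondary alcohol by a silyl triflate under lutidine buffering, which touches neither stereocentre, leaves the alkene, the aryl iodide and the benzylic aryl ether alone at this temperature, removes the acidic proton before the organomagnesium step and adds bulk that screens the amide carbonyl from external nucleophiles.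

Step 5
Reactants: 9 rac-anti-silyloxy iodoaryl Weinreb amide
Product: 12 rac-trans-3-(tert-butyldimethylsilyloxy)-3',4'-dimethoxy-7-prenyloxyflavanone [(2R,3R) drawn], via arylmagnesium chloride 10 (not isolated), via chelated magnesium hemiaminal 11 (not isolated)
Conditions: iPrMgCl·LiCl (1.2 equiv), THF (0.05 M), −30 to 0 °C; then sat. aq NH4Cl
Reagents that add atoms: none
Why: iPrMgCl·LiCl exchanges the C4a–I bond, an exchange assisted by the neighbouring aryloxy oxygen, to give arylmagnesium 10 and 2-iodopropane before the secondary Grignard reagent can add to the amide carbonyl, which is screened by the adjacent silyloxy group. Carbanionic C4a then attacks the Weinreb carbonyl (future C4), and the N-methoxy oxygen holds magnesium in the five-membered chelate 11, which survives until aqueous NH4Cl releases ketone 12, so over-addition is excluded. The closest known reaction type is the Parham cyclisation, halogen–metal exchange followed by intramolecular acylation of the aryl anion, which is established for chroman-4-ones. Ring C closes in the 6-exo-trig mode, the new ring running through C4a, C8a, O1, C2, C3 and C4. No lasting stereocentre is made, since the carbinolamine carbon of 11 becomes the carbonyl again, and the anti pair inherited from 9 simply becomes the diequatorial 2,3-trans pair of the flavanone. The step needs chemoselectivity for exchange and closure over intermolecular addition, α-deprotonation with loss of aryloxide or protonation, which low temperature, dilution, the short tether and the bulk around the amide secure, whereas site selectivity is settled by the iodine and the acid-free medium keeps the prenyl ether intact.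

Step 6
Reactants: 12 rac-trans-3-silyloxyflavanone
Product: 13 rac-trans-3-hydroxy-3',4'-dimethoxy-7-prenyloxyflavanone (dihydroflavonol) [(2R,3R) drawn]
Conditions: Bu4NF (1.2 equiv), AcOH (1.3 equiv), THF, 0 °C to rt
Reagents that add atoms: none
Why: Fluoride-driven cleavage of the Si–O bond, with acetic acid buffering the basicity of Bu4NF so that the flavanone is not opened to the chalcone by retro-oxa-Michael reaction, and any epimerisation at C2 or C3 would in any case be without consequence.

Step 7
Reactants: 13 rac-trans-dihydroflavonol
Product: 15 3-hydroxy-3',4'-dimethoxy-7-prenyloxyflavone (target CNP0167607.0), via 2-arylchroman-3,4-dione 14 (not isolated)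
Conditions: Dess–Martin periodinane (1.1 equiv), CH2Cl2, 0 °C to rt
Reagents that add atoms: none
Why: Dess–Martin oxidation of an α-hydroxy ketone to the 1,2-dione 14, whose C2–H is benzylic, α to oxygen and α to the new ketone and therefore tautomerises at once to the conjugated, hydrogen-bonded 3-hydroxychromen-4-one, which removes both stereocentres, while the reagent neither attacks the prenyl alkene nor cleaves the allylic ether as quinone or iodine oxidants could.

Compound list
1 | 4-iodoresorcinol | Oc1ccc(I)c(O)c1 | starting material
2 | prenyl bromide | CC(C)=CCBr | starting material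
3 | 2-iodo-5-(3-methylbut-2-enyloxy)phenol | Oc1cc(OCC=C(C)C)ccc1I | intermediate
4 | veratraldehyde | COc1ccc(C=O)cc1OC | starting material
5 | 2-chloro-N-methoxy-N-methylacetamide | CON(C)C(=O)CCl | starting material
6 | potassium 2-chloro-1-(3,4-dimethoxyphenyl)-3-[methoxy(methyl)amino]-3-oxopropan-1-olate (equilibrating diastereomers, not isolated) | CON(C)C(=O)C(Cl)C([O-])c1ccc(OC)c(OC)c1.[K+] | intermediate
7 | rac-trans-3-(3,4-dimethoxyphenyl)-N-methoxy-N-methyloxirane-2-carboxamide, (2R,3S) drawn | CON(C)C(=O)[C@@H]1O[C@H]1c2ccc(OC)c(OC)c2 | intermediate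
8 | rac-anti-3-(3,4-dimethoxyphenyl)-2-hydroxy-3-[2-iodo-5-(3-methylbut-2-enyloxy)phenoxy]-N-methoxy-N-methylpropanamide, (2R,3R) drawn | CON(C)C(=O)[C@H](O)[C@@H](c1ccc(OC)c(OC)c1)Oc1cc(OCC=C(C)C)ccc1I | intermediate
9 | rac-anti-2-(tert-butyldimethylsilyloxy)-3-(3,4-dimethoxyphenyl)-3-[2-iodo-5-(3-methylbut-2-enyloxy)phenoxy]-N-methoxy-N-methylpropanamide, (2R,3R) drawn | CON(C)C(=O)[C@H](O[Si](C)(C)C(C)(C)C)[C@@H](c1ccc(OC)c(OC)c1)Oc1cc(OCC=C(C)C)ccc1I | intermediate
10 | arylmagnesium chloride from 9, MgCl in place of iodine (not isolated) | CON(C)C(=O)[C@H](O[Si](C)(C)C(C)(C)C)[C@@H](c1ccc(OC)c(OC)c1)Oc1cc(OCC=C(C)C)ccc1[Mg]Cl | intermediate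
11 | chloromagnesium salt of the 4-[methoxy(methyl)amino]flavan-4-ol, 2,3-trans, C4 undefined (not isolated) | CON(C)C1(O[Mg]Cl)[C@H](O[Si](C)(C)C(C)(C)C)[C@@H](c2ccc(OC)c(OC)c2)Oc2cc(OCC=C(C)C)ccc21 | intermediate
12 | rac-trans-3-(tert-butyldimethylsilyloxy)-3',4'-dimethoxy-7-prenyloxyflavanone, (2R,3R) drawn | O=C1[C@H](O[Si](C)(C)C(C)(C)C)[C@@H](c2ccc(OC)c(OC)c2)Oc2cc(OCC=C(C)C)ccc12 | intermediate
13 | rac-trans-3-hydroxy-3',4'-dimethoxy-7-prenyloxyflavanone, (2R,3R) drawn | O=C1[C@H](O)[C@@H](c2ccc(OC)c(OC)c2)Oc2cc(OCC=C(C)C)ccc12 | intermediate
14 | 2-(3,4-dimethoxyphenyl)-7-prenyloxychroman-3,4-dione, C2 configurationally labile (not isolated) | O=C1C(=O)C(c2ccc(OC)c(OC)c2)Oc2cc(OCC=C(C)C)ccc12 | intermediate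
15 | 2-(3,4-dimethoxyphenyl)-3-hydroxy-7-(3-methylbut-2-enyloxy)chromen-4-one | COc1ccc(-c2oc3cc(OCC=C(C)C)ccc3c(=O)c2O)cc1OC | target

Total steps: 7. Longest linear sequence: 6 (steps 2 to 7, or equally step 1 followed by steps 3 to 7).

Steps most likely to fail

1. Step 5.
- Risk: exchange on the electron-rich ring may lag behind addition of the isopropyl group to the amide. The arylmagnesium may also be protonated, or may trigger loss of the aryloxide, before it cyclises.
- Fallback (from 9, back at 12): the closure is moved from the acyl to the aldehyde oxidation level and from magnesium to chromium. Reduction of 9 with iBu2AlH (THF, −78 °C) should give rac-anti-2-(tert-butyldimethylsilyloxy)-3-(3,4-dimethoxyphenyl)-3-(2-iodo-5-prenyloxyphenoxy)propanal F1. An intramolecular Nozaki–Hiyama–Kishi coupling (CrCl2, catalytic NiCl2, DMF, rt) forms the same C4–C4a bond under nearly neutral conditions. It gives 2,3-trans-3-(tert-butyldimethylsilyloxy)-3',4'-dimethoxy-7-prenyloxyflavan-4-ol F2 as a mixture of C4 epimers. Dess–Martin oxidation of the benzylic alcohol then returns to 12.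

2. Step 3.
- Risk: the hindered ortho-iodophenoxide may attack too slowly, attack at the carbon next to the amide may compete, or the labile electron-rich epoxide may decompose during prolonged heating.
- Fallback (from 4, back at 8): the C2–O1 bond is made by alcohol activation instead of epoxide opening. Horner–Wadsworth–Emmons olefination of 4 with diethyl [2-(methoxy(methyl)amino)-2-oxoethyl]phosphonate (NaH, THF, 0 °C) should give (E)-3-(3,4-dimethoxyphenyl)-N-methoxy-N-methylacrylamide F3. Upjohn dihydroxylation (catalytic OsO4, NMO, acetone–water), run before any prenyl group is present, gives rac-syn-3-(3,4-dimethoxyphenyl)-2,3-dihydroxy-N-methoxy-N-methylpropanamide F4. A Mitsunobu etherification with phenol 3 (PPh3, DIAD, THF, 0 °C) activates the more electron-rich benzylic hydroxyl in preference to the one next to the carbonyl. It displaces that hydroxyl with inversion, which gives the anti hydroxy ether 8.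

3. Step 1.
- Risk: discrimination between the two hydroxyl groups may be poor, and double alkylation or C-prenylation of the resorcinol ring may erode the supply of the phenol.
- Fallback (from 2, back at 3): only one free hydroxyl is present when the prenyl group is attached. Commercial resorcinol monobenzoate is iodinated para to its free hydroxyl (N-iodosuccinimide, catalytic TsOH, MeCN, rt) to give 5-hydroxy-2-iodophenyl benzoate F5. Alkylation with 2 (K2CO3, acetone, rt) gives 2-iodo-5-(3-methylbut-2-enyloxy)phenyl benzoate F6. Methanolysis of the ester (K2CO3, MeOH, rt) then releases 3.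

Further compounds
F1 | step 5 | rac-anti-2-(tert-butyldimethylsilyloxy)-3-(3,4-dimethoxyphenyl)-3-(2-iodo-5-prenyloxyphenoxy)propanal | O=C[C@H](O[Si](C)(C)C(C)(C)C)[C@@H](c1ccc(OC)c(OC)c1)Oc1cc(OCC=C(C)C)ccc1I
F2 | step 5 | 2,3-trans-3-(tert-butyldimethylsilyloxy)-3',4'-dimethoxy-7-prenyloxyflavan-4-ol (C4 epimers) | OC1[C@H](O[Si](C)(C)C(C)(C)C)[C@@H](c2ccc(OC)c(OC)c2)Oc2cc(OCC=C(C)C)ccc12
F3 | step 3 | (E)-3-(3,4-dimethoxyphenyl)-N-methoxy-N-methylacrylamide | CON(C)C(=O)/C=C/c1ccc(OC)c(OC)c1
F4 | step 3 | rac-syn-3-(3,4-dimethoxyphenyl)-2,3-dihydroxy-N-methoxy-N-methylpropanamide, (2R,3S) drawn | CON(C)C(=O)[C@H](O)[C@@H](O)c1ccc(OC)c(OC)c1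
F5 | step 1 | 5-hydroxy-2-iodophenyl benzoate | O=C(Oc1cc(O)ccc1I)c1ccccc1
F6 | step 1 | 2-iodo-5-(3-methylbut-2-enyloxy)phenyl benzoate | O=C(Oc1cc(OCC=C(C)C)ccc1I)c1ccccc1
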